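**Retrosynthetic overview**

1. The γ-lactone is closed last by an intramolecular Reformatsky reaction of a C7 2-bromopropanoate onto a C8 ketone inside the ten-membered ring (C17–C8 bond; sets C8 and C17).
2. The ten-membered ring comes from a Nozaki–Hiyama–Kishi closure of C6–C7; C9–C10 comes from a chelation-controlled Hosomi–Sakurai union of a C7–C9 glyceraldehyde unit with the ring A allylsilane, which also unveils the C11=C20 methylene.
3. Ring A is made by a boron-tethered intramolecular Diels–Alder reaction that forms C12–C13 and C14–C1 at once: diene C12=C11–C10=C1 (a 2-silylmethyl diene carrying the C2 carbinol) plus a (Z)-2-silyloxyvinylboronate as cis-ene-diol (C13=C14) equivalent.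
4. Enabling feature: in ring A (C1, C10–C14) the cis-diol carbons C13 and C14 carry no carbon substituent and lie between C12 and the quaternary C1, while O2 on the neighbouring C2 is 1,3 and cis to O14, so a C2–O–B–C14 tether can deliver the two-carbon unit; C10–H next to the C11 exo-methylene is the retron of an allylsilane (C10=C11–C20–Si).
5. Order of ring formation: ring A (step 10), ten-membered ring (step 21), lactone (step 25).

Key step: step 10

Remark: carbon numbers in names and comments are the briarane numbers of the target (ring A = C1, C10, C11, C12, C13, C14 with C20 on C11; ten-membered ring = C1 to C10; C15 on C1, C16 on C5, C18 on C17; lactone C7–O–C19(=O)–C17–C8).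
Assumption: compounds 1, 2, 7, 9, 18, 29 and 41 are taken as commercial, and the minor (E)-isomer of 20 is assumed to be removable by distillation.

**Route**

Step 1
Reactants: 1 2-(2-bromoethyl)-1,3-dioxolane; 2 propyne
Product: 5 2-[(3Z)-4-iodo-3-methylbut-3-en-1-yl]-1,3-dioxolane, via Grignard reagent 3 (not isolated), via alkenylcopper 4 (not isolated)
Conditions: Mg, THF, 25 °C; CuBr·SMe2, Et2O/Me2S, −45 °C; propyne, −25 °C; I2, −50 → 0 °C
Reagents that add atoms: iodine, II
Why: Normant syn-carbocupration of propyne (copper to the terminal carbon, alkyl and copper cis) followed by iodinolysis with retention should give the vinyl iodide with iodine cis to the chain, which fixes the (Z)-C5=C6 geometry and brings in C16.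

Step 2
Reactants: 5 2-[(3Z)-4-iodo-3-methylbut-3-en-1-yl]-1,3-dioxolane
Product: 6 (4Z)-5-iodo-4-methylpent-4-enal
Conditions: 1 M HCl, THF, 25 °C
Reagents that add atoms: water, O
Why: Acid-catalysed acetal hydrolysis should free the C2 aldehyde while the vinyl iodide is inert.

Step 3
Reactants: 7 2-[(trimethylsilyl)methyl]prop-2-en-1-ol
Product: 8 2-[(trimethylsilyl)methyl]prop-2-enal
Conditions: MnO2, CH2Cl2, 25 °C
Reagents that add atoms: none
Why: Neutral MnO2 oxidation of a primary allylic alcohol should give the enal without protodesilylation of the allylsilane.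

Step 4
Reactants: 8 2-[(trimethylsilyl)methyl]prop-2-enal; 9 ethyltriphenylphosphonium iodide
Product: 13 [(3Z)-4-iodo-2-methylidenepent-3-en-1-yl]trimethylsilane, via ethylidene ylide 10 (not isolated), via iodoethylphosphonium iodide 11 (not isolated), via iodo ylide 12 (not isolated)
Conditions: 9, n-BuLi, THF, 0 °C; I2, −78 °C; NaN(SiMe3)2, −78 → −20 °C; then 8, −78 → 0 °C
Reagents that add atoms: iodine, II
Why: Stork–Zhao-type Wittig olefination with the α-iodo ylide should give the 2-iodoalk-2-ene with iodine cis to the aldehyde-derived carbon, so that the later C2 substituent sits inside (cis to C11) on the C1=C10 bond.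

Step 5
Reactants: 13 [(3Z)-4-iodo-2-methylidenepent-3-en-1-yl]trimethylsilane; 6 (4Z)-5-iodo-4-methylpent-4-enal
Product: 15 rac-(1Z,6Z)-1-iodo-2,6-dimethyl-8-[(trimethylsilyl)methyl]nona-1,6,8-trien-5-ol, via dienyllithium 14 (not isolated)
Conditions: 13, t-BuLi (2 equiv), Et2O, −78 °C; then 6, −78 °C; H2O
Reagents that add atoms: none
Why: Iodine–lithium exchange with retention of alkene geometry and 1,2-addition of the alkenyllithium to the aldehyde should join C1 to C2 (racemic at C2), the vinyl iodide of 6 surviving because carbonyl addition is faster than exchange.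

Step 6
Reactants: 15 rac-(1Z,6Z)-1-iodo-2,6-dimethyl-8-[(trimethylsilyl)methyl]nona-1,6,8-trien-5-ol
Product: 16 (1Z,6Z)-1-iodo-2,6-dimethyl-8-[(trimethylsilyl)methyl]nona-1,6,8-trien-5-one
Conditions: MnO2, CH2Cl2, 0 °C, dark; used at once
Reagents that add atoms: none
Why: MnO2 oxidation of the secondary allylic alcohol should give the dienone under neutral conditions that do not isomerise the (Z)-enone, preparing a reagent-controlled reduction.

Step 7
Reactants: 16 (1Z,6Z)-1-iodo-2,6-dimethyl-8-[(trimethylsilyl)methyl]nona-1,6,8-trien-5-one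
Product: 17 (1Z,5S,6Z)-1-iodo-2,6-dimethyl-8-[(trimethylsilyl)methyl]nona-1,6,8-trien-5-ol
Conditions: (R)-2-methyl-CBS-oxazaborolidine (0.5 equiv), catecholborane, toluene, −78 °C; aq. NaOH work-up
Reagents that add atoms: none
Why: Corey–Bakshi–Shibata reduction, in which the α-methyl alkenyl group acts as the large substituent, should deliver hydride from the (R)-catalyst to give the (5S)-alcohol (C2 of the target), catecholborane at low temperature avoiding hydroboration of the diene.

Step 8
Reactants: 18 trimethyl(vinyloxy)silane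
Product: 20 [(Z)-2-bromoethenyl]oxy(trimethyl)silane, via dibromide 19 (not isolated)
Conditions: Br2, CH2Cl2, −78 °C; Et3N, −78 → 25 °C; distillation
Reagents that add atoms: bromine, BrBr
Why: Bromine addition to the silyl enol ether followed by amine-induced dehydrobromination should give mainly the (Z)-2-bromovinyl silyl ether, the favoured isomer of such 1,2-diheteroethenes.

Step 9
Reactants: 20 [(Z)-2-bromoethenyl]oxy(trimethyl)silane
Product: 23 diisopropyl [(Z)-2-(trimethylsilyloxy)ethenyl]boronate, via silyloxyvinyllithium 21 (not isolated), via borate complex 22 (not isolated)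
Conditions: t-BuLi (2 equiv), Et2O, −78 °C; B(OiPr)3, −78 °C; Me3SiCl, −78 → 25 °C; filtration, distillation
Reagents that add atoms: triisopropyl borate, CC(C)OB(OC(C)C)OC(C)C
Why: Bromine–lithium exchange with retention (the cis-β-silyloxyvinyllithium cannot eliminate anti), borylation to the ate complex and removal of one isopropoxide with Me3SiCl should give the (Z)-alkenylboronate under non-aqueous conditions that keep the silyl enol ether.

Step 10
Reactants: 17 (1Z,5S,6Z)-1-iodo-2,6-dimethyl-8-[(trimethylsilyl)methyl]nona-1,6,8-trien-5-ol; 23 diisopropyl [(Z)-2-(trimethylsilyloxy)ethenyl]boronate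
Product: 27 (1S,2R,3S)-3-[(1S,4Z)-1-hydroxy-5-iodo-4-methylpent-4-en-1-yl]-3-methyl-5-[(trimethylsilyl)methyl]cyclohex-4-ene-1,2-diol, via mixed boronate 24 (not isolated), via cycloadduct 25 (not isolated), via cyclic borate 26 (not isolated)
Conditions: 17 + 23 (1.3 equiv), toluene, 40 °C, reduced pressure (removal of i-PrOH); toluene (0.02 M), BHT, sealed tube, 150 °C; Me3NO, THF, 60 °C; K2CO3, MeOH, 25 °C
Reagents that add atoms: trimethylamine N-oxide, C[N+](C)(C)[O-]
Why: Alcohol exchange at boron links O2 of 17 to the boron of 23 (C2–O–B–C14 tether, 24), and on heating the (Z)-alkenylboronate adds suprafacially across the diene C12=C11–C10=C1 in a concerted thermal [4+2] cycloaddition that forms C12–C13 and C14–C1 together, after which Me3NO oxidises C14–B to C14–O with retention and methanolysis frees the triol. The closest known reaction type is the alkenylboronate-tethered intramolecular Diels–Alder reaction of 2,4-dienols followed by oxidative work-up. Two rings close: ring A (the six-membered carbocycle) by the [4+2] addition, and the temporary 1,2-oxaborolane C1–C2–O–B–C14 as the five-membered ring of a cycloaddition with a three-atom tether, which must be cis-fused because C2 is the inside (Z) substituent of the diene terminus. The quaternary C1 follows from that cis fusion (C14–B, later O14, cis to C2 and C15 trans), C13 and C14 from the (Z)-geometry of the dienophile transferred suprafacially (O13 cis to O14), and the absolute sense from the C2 carbinol centre of step 7, whose hydrogen must lie inside over C12 (allylic 1,3-strain) so that C3 points away and only one diene face can be reached by the tethered boronate. The step needs regioselectivity (C14 and not C13 to C1, fixed by the tether), exo/endo selectivity (fixed by the Z-diene and the short tether) and facial selectivity (fixed by C2), and it must outrun the thermal [1,5]-hydrogen shift of the (Z)-dienyl carbinol, which the intramolecular delivery should secure.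

Step 11
Reactants: 27 ring A triol
Product: 28 (1S,2R,3S)-3-[(1S,4Z)-1-acetoxy-5-iodo-4-methylpent-4-en-1-yl]-3-methyl-5-[(trimethylsilyl)methyl]cyclohex-4-ene-1,2-diyl diacetate
Conditions: Ac2O, DMAP, pyridine, 25 °C
Reagents that add atoms: acetic anhydride, CC(=O)OC(C)=O
Why: DMAP-catalysed acetylation should esterify all three secondary alcohols (those at C2 and C14 are neopentyl), installing the final C2, C13 and C14 acetates early.

Step 12
Reactants: 29 (S)-(2,2-dimethyl-1,3-dioxolan-4-yl)methanol
Product: 30 tert-butyl{[(4R)-2,2-dimethyl-1,3-dioxolan-4-yl]methoxy}diphenylsilane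
Conditions: t-BuPh2SiCl, imidazole, DMF, 25 °C
Reagents that add atoms: tert-butyl(chloro)diphenylsilane, CC(C)(C)[Si](Cl)(c1ccccc1)c1ccccc1
Why: Silylation of the primary alcohol should protect the later C7 oxygen with a group that survives acid and Lewis acid.

Step 13
Reactants: 30 tert-butyl{[(4R)-2,2-dimethyl-1,3-dioxolan-4-yl]methoxy}diphenylsilane
Product: 31 (2R)-3-[(tert-butyldiphenylsilyl)oxy]propane-1,2-diol
Conditions: AcOH/H2O 4:1, 40 °C
Reagents that add atoms: none
Why: Acid hydrolysis of the terminal acetonide should free the diol, the tert-butyldiphenylsilyl ether being stable to aqueous acetic acid.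

Step 14
Reactants: 31 (2R)-3-[(tert-butyldiphenylsilyl)oxy]propane-1,2-diol
Product: 32 tert-butyl{[(4R)-2-(4-methoxyphenyl)-1,3-dioxolan-4-yl]methoxy}diphenylsilane
Conditions: 4-methoxybenzaldehyde dimethyl acetal, PPTS (cat.), CH2Cl2, 25 °C
Reagents that add atoms: 4-methoxybenzaldehyde dimethyl acetal, COc1ccc(C(OC)OC)cc1
Why: Acid-catalysed transacetalisation should give the 4-methoxybenzylidene acetal (acetal carbon as a mixture, which is irrelevant).

Step 15
Reactants: 32 tert-butyl{[(4R)-2-(4-methoxyphenyl)-1,3-dioxolan-4-yl]methoxy}diphenylsilane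
Product: 33 (2R)-3-[(tert-butyldiphenylsilyl)oxy]-2-[(4-methoxyphenyl)methoxy]propan-1-ol
Conditions: i-Bu2AlH, CH2Cl2, −78 → 0 °C; aq. potassium sodium tartrate
Reagents that add atoms: none
Why: Regioselective reductive opening of the benzylidene acetal, in which aluminium binds the less hindered primary oxygen, should leave the 4-methoxybenzyl ether on the secondary oxygen (later O8) and a free primary alcohol.

Step 16
Reactants: 33 (2R)-3-[(tert-butyldiphenylsilyl)oxy]-2-[(4-methoxyphenyl)methoxy]propan-1-ol
Product: 34 (2S)-3-[(tert-butyldiphenylsilyl)oxy]-2-[(4-methoxyphenyl)methoxy]propanal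
Conditions: Dess–Martin periodinane, pyridine, CH2Cl2, 0 °C
Reagents that add atoms: none
Why: Dess–Martin oxidation should give the α-alkoxy aldehyde (C9) without epimerisation of the temporary C8 centre.

Step 17
Reactants: 28 ring A triacetate; 34 (2S)-3-[(tert-butyldiphenylsilyl)oxy]-2-[(4-methoxyphenyl)methoxy]propanal
Product: 35 C9 alcohol
Conditions: 34, SnCl4 (1.1 equiv), CH2Cl2, −78 °C; then 28, −78 °C; aq. NaHCO3
Reagents that add atoms: none
Why: In this Hosomi–Sakurai allylation (SE2') the SnCl4 chelate of the α-alkoxy aldehyde should be attacked by C10 of the allylsilane, with loss of silicon and shift of the double bond to C11=C20. C9 is set by the Cram-chelate model (8,9-syn). C10 is set by attack anti to the pseudoaxial C1–C2 bond, on the face opposite O13 and O14, through an antiperiplanar open transition state that places C8 next to H-10 and not next to the quaternary C1.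

Step 18
Reactants: 35 C9 alcohol
Product: 36 tetraacetate silyl ether
Conditions: Ac2O, DMAP, pyridine, 25 °C
Reagents that add atoms: acetic anhydride, CC(=O)OC(C)=O
Why: DMAP-catalysed acetylation should install the fourth and last acetate at C9.

Step 19
Reactants: 36 tetraacetate silyl ether
Product: 37 C7 primary alcohol
Conditions: HF·pyridine, pyridine/THF, 0 → 25 °C
Reagents that add atoms: none
Why: Buffered fluoride cleavage of the primary silyl ether should free O7 without touching the acetates, the 4-methoxybenzyl ether or the alkenes.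

Step 20
Reactants: 37 C7 primary alcohol
Product: 38 C7 aldehyde
Conditions: Dess–Martin periodinane, pyridine, CH2Cl2, 0 °C
Reagents that add atoms: none
Why: Buffered Dess–Martin oxidation should give the α-alkoxy aldehyde without β-elimination of the C9 acetate.

Step 21
Reactants: 38 C7 aldehyde
Product: 40 macrocyclic C7 alcohol, via alkenylchromium 39 (not isolated)
Conditions: CrCl2 (10 equiv), NiCl2 (0.1 equiv), DMSO/THF 3:1, 0.002 M, slow addition, 25 °C
Reagents that add atoms: none
Why: In this Nozaki–Hiyama–Kishi macrocyclisation the vinyl iodide should be activated by zerovalent nickel formed in situ, pass to trivalent chromium and add chemoselectively to the aldehyde with retention of the (Z)-alkene, closing the ten-membered ring; Felkin–Anh addition anti to the C8 ether should set C7 (7,8-anti).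

Step 22
Reactants: 40 macrocyclic C7 alcohol; 41 2-bromopropanoyl bromide
Product: 42 C7 2-bromopropanoate
Conditions: pyridine, CH2Cl2, −20 °C
Reagents that add atoms: none
Why: Acylation of the allylic C7 alcohol with the acid bromide should attach C17 to C19 with retention at C7, the bromide-bearing carbon being a mixture that is erased on enolate formation.

Step 23
Reactants: 42 C7 2-bromopropanoate
Product: 43 C8 alcohol
Conditions: DDQ, CH2Cl2/pH 7 buffer, 0 °C
Reagents that add atoms: none
Why: Oxidative cleavage of the 4-methoxybenzyl ether by DDQ should free O8 under neutral conditions compatible with the acetates, the bromo ester and the alkenes.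

Step 24
Reactants: 43 C8 alcohol
Product: 44 C8 ketone
Conditions: Dess–Martin periodinane, pyridine, CH2Cl2, 0 °C
Reagents that add atoms: none
Why: Dess–Martin oxidation should convert the temporary C8 carbinol, which has relayed chirality to C9 and C7, into the ketone under non-basic conditions that do not epimerise C7 or C9.

Step 25
Reactants: 44 C8 ketone
Product: 46 Frajunolide E, via zinc enolate 45 (not isolated)
Conditions: Zn dust (Me3SiCl-activated), THF, 0 → 25 °C; pH 7 buffer
Reagents that add atoms: none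
Why: In this intramolecular Reformatsky reaction zinc, chosen over SmI2 so that the α-acyloxy ketone is not cleaved reductively, should insert into the C–Br bond, and the enolate held on O7 should add 5-exo to the C8 ketone from the face of O7. The ten-membered ring keeps C6–C7 near the carbonyl plane and anti to C9, so the lactone should be trans-fused (8-OH cis to C6), with the C18 methyl turned away from C9 (cis to 8-OH).

**Compound list**

1 | 2-(2-bromoethyl)-1,3-dioxolane | BrCCC1OCCO1 | starting material
2 | propyne | CC#C | starting material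
3 | [2-(1,3-dioxolan-2-yl)ethyl]magnesium bromide | Br[Mg]CCC1OCCO1 | intermediate
4 | [(1Z)-4-(1,3-dioxolan-2-yl)-2-methylbut-1-en-1-yl]copper (MgBr2 complex; copper cis to the chain) | [Cu]/C=C(C)\CCC1OCCO1 | intermediate
5 | 2-[(3Z)-4-iodo-3-methylbut-3-en-1-yl]-1,3-dioxolane | I/C=C(C)\CCC1OCCO1 | intermediate
6 | (4Z)-5-iodo-4-methylpent-4-enal | I/C=C(C)\CCC=O | intermediate
7 | 2-[(trimethylsilyl)methyl]prop-2-en-1-ol | C=C(CO)C[Si](C)(C)C | starting material
8 | 2-[(trimethylsilyl)methyl]prop-2-enal | C=C(C=O)C[Si](C)(C)C | intermediate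
9 | ethyltriphenylphosphonium iodide | CC[P+](c1ccccc1)(c1ccccc1)c1ccccc1.[I-] | starting material
10 | ethylidene(triphenyl)phosphorane | CC=P(c1ccccc1)(c1ccccc1)c1ccccc1 | intermediate
11 | (1-iodoethyl)triphenylphosphonium iodide | CC(I)[P+](c1ccccc1)(c1ccccc1)c1ccccc1.[I-] | intermediate
12 | (1-iodoethylidene)triphenylphosphorane | CC(I)=P(c1ccccc1)(c1ccccc1)c1ccccc1 | intermediate
13 | [(3Z)-4-iodo-2-methylidenepent-3-en-1-yl]trimethylsilane (iodine cis to C11) | C[Si](C)(C)CC(=C)/C=C(C)\I | intermediate
14 | dienyllithium: 13 with lithium in place of iodine, geometry retained | C[Si](C)(C)CC(=C)/C=C(C)\[Li] | intermediate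
15 | rac-(1Z,6Z)-1-iodo-2,6-dimethyl-8-[(trimethylsilyl)methyl]nona-1,6,8-trien-5-ol | C[Si](C)(C)CC(=C)/C=C(C)\C(O)CC/C(C)=C\I | intermediate
16 | (1Z,6Z)-1-iodo-2,6-dimethyl-8-[(trimethylsilyl)methyl]nona-1,6,8-trien-5-one | C[Si](C)(C)CC(=C)/C=C(C)\C(=O)CC/C(C)=C\I | intermediate
17 | (1Z,5S,6Z)-1-iodo-2,6-dimethyl-8-[(trimethylsilyl)methyl]nona-1,6,8-trien-5-ol (C5 of this name = C2 of the target) | C[Si](C)(C)CC(=C)/C=C(C)\[C@@H](O)CC/C(C)=C\I | intermediate
18 | trimethyl(vinyloxy)silane | C=CO[Si](C)(C)C | starting material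
19 | (1,2-dibromoethoxy)trimethylsilane | BrCC(Br)O[Si](C)(C)C | intermediate
20 | [(Z)-2-bromoethenyl]oxy(trimethyl)silane | Br/C=C\O[Si](C)(C)C | intermediate
21 | [(Z)-2-(trimethylsilyloxy)ethenyl]lithium | [Li]/C=C\O[Si](C)(C)C | intermediate
22 | lithium triisopropoxy[(Z)-2-(trimethylsilyloxy)ethenyl]borate | [Li+].CC(C)O[B-](OC(C)C)(OC(C)C)/C=C\O[Si](C)(C)C | intermediate
23 | diisopropyl [(Z)-2-(trimethylsilyloxy)ethenyl]boronate | CC(C)OB(OC(C)C)/C=C\O[Si](C)(C)C | intermediate
24 | mixed boronate: isopropyl ester of the (Z)-2-(trimethylsilyloxy)ethenylboronic acid in which the C2 oxygen of 17 is the second ester oxygen | C[Si](C)(C)CC(=C)/C=C(C)\[C@@H](OB(OC(C)C)/C=C\O[Si](C)(C)C)CC/C(C)=C\I | intermediate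
25 | cycloadduct: ring A cyclohexene (C10=C11, CH2SiMe3 on C11) cis-fused at C1–C14 to a 1,2-oxaborolane (C1–C2–O–B–C14, B–O-i-Pr); 13-OSiMe3 cis to the C14–B bond, C15 trans | C[Si](C)(C)CC1=C[C@@]2(C)[C@H](CC/C(C)=C\I)OB(OC(C)C)[C@H]2[C@@H](O[Si](C)(C)C)C1 | intermediate
26 | cyclic borate: as 25 with oxygen inserted into C14–B (1,3,2-dioxaborinane bridging O2 and O14) | C[Si](C)(C)CC1=C[C@@]2(C)[C@H](CC/C(C)=C\I)OB(OC(C)C)O[C@H]2[C@@H](O[Si](C)(C)C)C1 | intermediate
27 | ring A triol: (1S,2R,3S)-3-[(1S,4Z)-1-hydroxy-5-iodo-4-methylpent-4-en-1-yl]-3-methyl-5-[(trimethylsilyl)methyl]cyclohex-4-ene-1,2-diol (ring C1 = C13, C2 = C14, C3 = C1 of the target; 13-OH, 14-OH and the C2 chain on one face, C15 on the other) | C[Si](C)(C)CC1=C[C@@](C)([C@@H](O)CC/C(C)=C\I)[C@@H](O)[C@@H](O)C1 | intermediate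
28 | ring A triacetate: (1S,2R,3S)-3-[(1S,4Z)-1-acetoxy-5-iodo-4-methylpent-4-en-1-yl]-3-methyl-5-[(trimethylsilyl)methyl]cyclohex-4-ene-1,2-diyl diacetate | C[Si](C)(C)CC1=C[C@@](C)([C@@H](OC(C)=O)CC/C(C)=C\I)[C@@H](OC(C)=O)[C@@H](OC(C)=O)C1 | intermediate
29 | (S)-(2,2-dimethyl-1,3-dioxolan-4-yl)methanol | CC1(C)OC[C@H](CO)O1 | starting material
30 | tert-butyl{[(4R)-2,2-dimethyl-1,3-dioxolan-4-yl]methoxy}diphenylsilane | CC1(C)OC[C@H](CO[Si](c2ccccc2)(c2ccccc2)C(C)(C)C)O1 | intermediate
31 | (2R)-3-[(tert-butyldiphenylsilyl)oxy]propane-1,2-diol | OC[C@@H](O)CO[Si](c1ccccc1)(c1ccccc1)C(C)(C)C | intermediate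
32 | tert-butyl{[(4R)-2-(4-methoxyphenyl)-1,3-dioxolan-4-yl]methoxy}diphenylsilane (both acetal epimers) | COc1ccc(cc1)C1OC[C@H](CO[Si](c2ccccc2)(c2ccccc2)C(C)(C)C)O1 | intermediate
33 | (2R)-3-[(tert-butyldiphenylsilyl)oxy]-2-[(4-methoxyphenyl)methoxy]propan-1-ol | OC[C@@H](OCc1ccc(OC)cc1)CO[Si](c1ccccc1)(c1ccccc1)C(C)(C)C | intermediate
34 | (2S)-3-[(tert-butyldiphenylsilyl)oxy]-2-[(4-methoxyphenyl)methoxy]propanal (C1 = C9, C2 = C8, C3 = C7 of the target) | O=C[C@@H](OCc1ccc(OC)cc1)CO[Si](c1ccccc1)(c1ccccc1)C(C)(C)C | intermediate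
35 | C9 alcohol: ring A with C11=C20 methylidene, 13,14-cis-diacetate and on C1 the C15 methyl and the (2S)-2-acetoxy-(Z)-C5=C6 vinyl iodide chain; C10 carries, trans to C2, the chain C9H(OH)–C8H(O-4-methoxybenzyl)–C7H2O-SiPh2-t-Bu (8,9-syn); C1, C2, C9, C10, C13, C14 as in the target | C=C1C[C@H](OC(C)=O)[C@H](OC(C)=O)[C@](C)([C@@H](OC(C)=O)CC/C(C)=C\I)[C@H]1[C@H](O)[C@@H](OCc1ccc(OC)cc1)CO[Si](c1ccccc1)(c1ccccc1)C(C)(C)C | intermediate
36 | tetraacetate silyl ether: 35 with 9-OAc | C=C1C[C@H](OC(C)=O)[C@H](OC(C)=O)[C@](C)([C@@H](OC(C)=O)CC/C(C)=C\I)[C@H]1[C@H](OC(C)=O)[C@@H](OCc1ccc(OC)cc1)CO[Si](c1ccccc1)(c1ccccc1)C(C)(C)C | intermediate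
37 | C7 primary alcohol: 36 with free C7–OH | C=C1C[C@H](OC(C)=O)[C@H](OC(C)=O)[C@](C)([C@@H](OC(C)=O)CC/C(C)=C\I)[C@H]1[C@H](OC(C)=O)[C@@H](OCc1ccc(OC)cc1)CO | intermediate
38 | C7 aldehyde: 37 oxidised at C7 | C=C1C[C@H](OC(C)=O)[C@H](OC(C)=O)[C@](C)([C@@H](OC(C)=O)CC/C(C)=C\I)[C@H]1[C@H](OC(C)=O)[C@@H](OCc1ccc(OC)cc1)C=O | intermediate
39 | alkenylchromium: 38 with CrCl2 (trivalent chromium) in place of iodine at C6 | C=C1C[C@H](OC(C)=O)[C@H](OC(C)=O)[C@](C)([C@@H](OC(C)=O)CC/C(C)=C\[Cr](Cl)Cl)[C@H]1[C@H](OC(C)=O)[C@@H](OCc1ccc(OC)cc1)C=O | intermediate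
40 | macrocyclic C7 alcohol: ring A trans-fused to the ten-membered ring (C1–C10, (5Z)-alkene); 2,9,13,14-tetraacetate, 8-O-(4-methoxybenzyl), 7-OH (7,8-anti, 8,9-syn); C1, C2, C7, C9, C10, C13, C14 as in the target | C=C1C[C@H](OC(C)=O)[C@H](OC(C)=O)[C@]2(C)[C@@H](OC(C)=O)CC/C(C)=C\[C@H](O)[C@H](OCc3ccc(OC)cc3)[C@@H](OC(C)=O)[C@@H]12 | intermediate
41 | 2-bromopropanoyl bromide (racemic) | CC(Br)C(Br)=O | starting material
42 | C7 2-bromopropanoate: 40 acylated at O7 (both epimers at the CHBr carbon) | C=C1C[C@H](OC(C)=O)[C@H](OC(C)=O)[C@]2(C)[C@@H](OC(C)=O)CC/C(C)=C\[C@H](OC(=O)C(C)Br)[C@H](OCc3ccc(OC)cc3)[C@@H](OC(C)=O)[C@@H]12 | intermediate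
43 | C8 alcohol: 42 with free 8-OH | C=C1C[C@H](OC(C)=O)[C@H](OC(C)=O)[C@]2(C)[C@@H](OC(C)=O)CC/C(C)=C\[C@H](OC(=O)C(C)Br)[C@H](O)[C@@H](OC(C)=O)[C@@H]12 | intermediate
44 | C8 ketone: 43 oxidised at C8 | C=C1C[C@H](OC(C)=O)[C@H](OC(C)=O)[C@]2(C)[C@@H](OC(C)=O)CC/C(C)=C\[C@H](OC(=O)C(C)Br)C(=O)[C@@H](OC(C)=O)[C@@H]12 | intermediate
45 | zinc enolate: bromozinc ester enolate of 44 (C17=C19–O–ZnBr) | C=C1C[C@H](OC(C)=O)[C@H](OC(C)=O)[C@]2(C)[C@@H](OC(C)=O)CC/C(C)=C\[C@H](OC(O[Zn]Br)=CC)C(=O)[C@@H](OC(C)=O)[C@@H]12 | intermediate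
46 | Frajunolide E | C=C1C[C@H](OC(C)=O)[C@H](OC(C)=O)[C@]2(C)[C@@H](OC(C)=O)CC/C(C)=C\[C@@H]3OC(=O)[C@H](C)[C@@]3(O)[C@@H](OC(C)=O)[C@@H]12 | target

**Step count and risks**

Total step count: 25. Longest linear sequence: 16 steps (1, 2, 5, 6, 7, 10, 11, 17–25).

Steps most likely to fail:

1. Step 10 (key cycloaddition). What may go wrong: the B–O tether exchanges or the boronate is protodeboronated at the temperature the donor-substituted dienophile needs, so that loss of the tether or the thermal [1,5]-hydrogen shift of the (Z)-dienyl carbinol overtakes the cycloaddition. Fallback, setting out from 17 (with the lithium reagent 21 of step 9) and coming back at 27: a temporary silicon connection in place of boron. Quenching 21 with Me2SiCl2 should give chloro(dimethyl)[(Z)-2-(trimethylsilyloxy)ethenyl]silane F1. Silylation of 17 with it (imidazole, CH2Cl2) should give the hydrolytically robust silyl ether triene F2, which can be purified and heated longer (toluene, 170 °C) to reach the cis-fused oxasilolane cycloadduct F3 by the same tethered [4+2] mode and the same stereocontrol. Tamao–Fleming oxidation (KF, KHCO3, H2O2, THF/MeOH) should then convert C14–Si into C14–OH with retention and free O2 and O13, giving 27.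

2. Step 17 (fragment union). What may go wrong: slow attack at the neopentyl C10 lets protodesilylation compete, and approach to the wrong face of C10 or a mismatch between ring control and chelate control erodes the selectivity at C9 and C10.

3. Step 21 (ten-membered ring). What may go wrong: oligomerisation in place of ring closure because of the transannular strain of closing at an sp3 carbinol carbon, or poor facial selectivity at C7. Fallback, setting out from 38 and coming back at 40: close the ring as a ketone and set C7 afterwards. Pinnick oxidation of 38 (NaClO2, NaH2PO4, 2-methylbut-2-ene, t-BuOH/H2O) should give the carboxylic acid F4. 2,2'-Dipyridyl disulfide and PPh3 should convert it into the S-(pyridin-2-yl) thioester F5. Intramolecular nickel/zirconium-mediated ketone synthesis between the vinyl iodide and the thioester (NiBr2·(4,4'-di-tert-butyl-2,2'-bipyridine), Cp2ZrCl2, Zn dust, DMI/THF, high dilution) should close the ring as the macrocyclic enone F6. Chelation-controlled reduction with Zn(BH4)2 (Et2O, −40 °C) should then give the 7,8-anti alcohol 40.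

Further compounds

F1 | step 10 | chloro(dimethyl)[(Z)-2-(trimethylsilyloxy)ethenyl]silane | C[Si](C)(C)O/C=C\[Si](C)(C)Cl
F2 | step 10 | silyl ether triene: 17 with its C2 oxygen bound to the SiMe2 group of F1 | C[Si](C)(C)CC(=C)/C=C(C)\[C@@H](O[Si](C)(C)/C=C\O[Si](C)(C)C)CC/C(C)=C\I
F3 | step 10 | oxasilolane cycloadduct: as 25 with SiMe2 in place of B–O-i-Pr | C[Si](C)(C)CC1=C[C@@]2(C)[C@H](CC/C(C)=C\I)O[Si](C)(C)[C@H]2[C@@H](O[Si](C)(C)C)C1
F4 | step 21 | C7 carboxylic acid from 38 | C=C1C[C@H](OC(C)=O)[C@H](OC(C)=O)[C@](C)([C@@H](OC(C)=O)CC/C(C)=C\I)[C@H]1[C@H](OC(C)=O)[C@@H](OCc1ccc(OC)cc1)C(O)=O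
F5 | step 21 | S-(pyridin-2-yl) thioester of F4 | C=C1C[C@H](OC(C)=O)[C@H](OC(C)=O)[C@](C)([C@@H](OC(C)=O)CC/C(C)=C\I)[C@H]1[C@H](OC(C)=O)[C@@H](OCc1ccc(OC)cc1)C(=O)Sc1ccccn1
F6 | step 21 | macrocyclic enone: 40 with a C7 ketone | C=C1C[C@H](OC(C)=O)[C@H](OC(C)=O)[C@]2(C)[C@@H](OC(C)=O)CC/C(C)=C\C(=O)[C@H](OCc3ccc(OC)cc3)[C@@H](OC(C)=O)[C@@H]12
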